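**Retrosynthetic overview**

1. Ring A is the central phloroglucinol (butanoyl on carbon 1, OH on carbons 2, 4 and 6, CH2 bridges on carbons 3 and 5); each outer ring B is B1 (bridge carbon), B2 OH, B3 butanoyl, B4 OH, B5 CH3, B6 OCH3. The route rests on reading each ring B as a folded chain: B4–B5–B6–B1 is a 2-methylacetoacetate unit whose gamma carbon B1 carries the bridge CH2, and B2–B3 with the butanoyl chain is a 3-oxohexanoate unit.
2. Late disconnections: the aryl–C(=O) bond at carbon 1 of ring A (Houben–Hoesch), the three benzyl ethers of ring A, and the two B6 O–CH3 bonds (methylation of the one unchelated hydroxyl of each ring B).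
3. Key disconnection: bonds B1–B2 (gamma-acylation) and B3–B4 (Claisen) of both rings B at once, back to a ring A bis(2-methyl-3-oxopentanoate) and two molecules of methyl 3-oxohexanoate. Ring A comes from phloroglucinol; both rings B form together in this one step.
4. The bis(beta-keto ester) is reached in four steps without any benzylic halide of the electron-rich ring: Vilsmeier diformylation, benzylation, reductive Meldrum's acid homologation of both aldehydes, and Masamune chain extension with a methylmalonate half-ester.

Key step: step 5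

Remark: methyl hydrogen methylmalonate (10) is taken as a purchasable reagent, and 10, 12 and 15 are used as stereoisomer mixtures because their sp3 stereocentres are lost or become aromatic carbons of the achiral target.
Remark: where a step consumes more than one equivalent of a building block, the numbered reactant counts as the first equivalent and each further equivalent that delivers atoms to the product is entered as a reagent.

**Route**

Step 1
Reactants: 1 phloroglucinol
Product: 3 2,4,6-trihydroxybenzene-1,3-dicarbaldehyde, via bis(iminium) dichloride 2 (not isolated)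
Conditions: POCl3 (2.4 equiv), DMF (2.6 equiv), 1,4-dioxane, 0 °C to rt; then H2O
Reagents that add atoms: N,N-dimethylformamide (two equivalents) CN(C)C=O.CN(C)C=O; water (two equivalents) O.O
Why: Vilsmeier–Haack formylation, in which the chloroiminium ion attacks the phloroglucinol nucleus twice (the third position is deactivated by the two iminium groups) and water hydrolyses the bis(iminium) salt to the dialdehyde.

Step 2
Reactants: 3 2,4,6-trihydroxybenzene-1,3-dicarbaldehyde; 4 benzyl bromide
Product: 5 2,4,6-tris(benzyloxy)benzene-1,3-dicarbaldehyde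
Conditions: 4 (3.6 equiv in all), K2CO3 (4 equiv), DMF, 70 °C
Reagents that add atoms: benzyl bromide (two further equivalents) BrCc1ccccc1.BrCc1ccccc1
Why: Williamson ether synthesis (SN2) on all three hydroxyls, in which the two formyl groups lower the carbon nucleophilicity of the phenoxide so that O-benzylation should prevail, the chelated hydroxyls needing the excess of 4 and heat.

Step 3
Reactants: 5 2,4,6-tris(benzyloxy)benzene-1,3-dicarbaldehyde; 6 Meldrum's acid (2,2-dimethyl-1,3-dioxane-4,6-dione)
Product: 9 3,3'-[2,4,6-tris(benzyloxy)-1,3-phenylene]dipropanoic acid, via bis(arylidene) Meldrum's acid adduct 7 (not isolated), via bis(benzyl) Meldrum's acid adduct 8 (not isolated)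
Conditions: 6 (2.3 equiv in all), HCO2H–Et3N (5:2), 95 °C; then H2O, aq. HCl
Reagents that add atoms: Meldrum's acid (second equivalent) CC1(C)OC(=O)CC(=O)O1; water (two equivalents) O.O
Why: Knoevenagel condensation with Meldrum's acid, conjugate reduction of the arylidene by formate (hydride transfer) and hydrolysis–decarboxylation in one pot (the water set free in the condensation opens the dioxanedione rings) should turn each non-enolisable aldehyde into a CH2CH2CO2H arm without hydrogen gas, which would attack the benzyl ethers.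

Step 4
Reactants: 9 3,3'-[2,4,6-tris(benzyloxy)-1,3-phenylene]dipropanoic acid; 10 methyl hydrogen methylmalonate (3-methoxy-2-methyl-3-oxopropanoic acid)
Product: 12 dimethyl 5,5'-[2,4,6-tris(benzyloxy)-1,3-phenylene]bis(2-methyl-3-oxopentanoate), via bis(acyl imidazolide) 11 (not isolated)
Conditions: 1,1'-carbonyldiimidazole (2.3 equiv), THF, rt; then 10 (3 equiv in all), MgCl2, Et3N, MeCN, rt to 45 °C; aq. HCl
Reagents that add atoms: methyl hydrogen methylmalonate (second equivalent) COC(=O)C(C)C(=O)O
Why: Masamune–Brooks chain extension, in which each acyl imidazolide C-acylates the magnesium enolate of the malonic half-ester and decarboxylation on acidification leaves the 2-methyl beta-keto ester under conditions that do not touch the benzyl ethers.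

Step 5
Reactants: 12 dimethyl 5,5'-[2,4,6-tris(benzyloxy)-1,3-phenylene]bis(2-methyl-3-oxopentanoate); 13 methyl 3-oxohexanoate
Product: 16 1,3,5-tris(benzyloxy)-2,4-bis[(3-butanoyl-2,4,6-trihydroxy-5-methylphenyl)methyl]benzene, via tetralithium tetraanion 14 (not isolated), via bis(triketo ester) 15 (not isolated)
Conditions: LiN(iPr)2 (4.2 equiv), THF, −78 to 0 °C; lithium enolate of 13 (3 equiv in all; from 13 and LiN(iPr)2, THF), −78 °C to rt; then MeOH, 60 °C; aq. HCl
Reagents that add atoms: methyl 3-oxohexanoate (second equivalent) CCCC(=O)CC(=O)OC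
Why: Proposed new method: LiN(iPr)2 turns each arm of 12 into its alpha,gamma-dianion, whose terminal carbanion B1 adds to the ester carbonyl of the enolate of 13 (used as the enolate so that its ketone and acidic CH2 are masked) and expels methoxide to form B1–B2, giving on each arm a 2-methyl-3,5,7-triketo ester (15) that is formed as a polyenolate, the new acidic B1–H being taken up by the lithium methoxide set free, so that it should not quench carbanion that has not yet reacted. In the methanol/LiOMe phase proton exchange frees ester carbon B4, the carbanion B3 held between two carbonyls attacks it in a 6-exo-trig Claisen (Dieckmann-type) closure, and loss of methoxide followed by enolisation gives each aromatic ring B with the butanoyl group already on B3. The closest known reactions are the gamma-acylation of beta-keto ester dianions by esters and by salts of beta-keto esters and the base-induced Claisen cyclisation of 3,5,7-triketo esters to acylphloroglucinols; untested here are the branched gamma carbon, the alpha-methyl group and the run in two directions with both closures in one flask. No stereocentre is formed, and the uncontrolled sp3 centres of 12 and 15 vanish on aromatisation. The step needs gamma- over alpha-acylation, which the more basic terminal carbanion and the tertiary, enolate-bound alpha carbon B5 should secure, and Claisen over aldol or lactone closure: an aldol attack of B5 on the butanoyl carbonyl would make B5 quaternary and cannot lead to an arene, while alkoxide reopens lactones, so only the phloroglucinol fold should reach the stable phenoxide.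

Step 6
Reactants: 16 1,3,5-tris(benzyloxy)-2,4-bis[(3-butanoyl-2,4,6-trihydroxy-5-methylphenyl)methyl]benzene
Product: 17 1,3,5-tris(benzyloxy)-2,4-bis[(3-butanoyl-2,4-dihydroxy-6-methoxy-5-methylphenyl)methyl]benzene
Conditions: Me2SO4 (2.1 equiv), K2CO3 (2.2 equiv), acetone, rt
Reagents that add atoms: dimethyl sulfate (two equivalents) COS(=O)(=O)OC.COS(=O)(=O)OC
Why: Williamson O-methylation under substrate control, since in each ring B the B6 hydroxyl is para to the butanoyl group, not hydrogen-bonded to it and the most acidic, so with one equivalent of Me2SO4 per ring it should be etherified ahead of the chelated B2 and B4 hydroxyls.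

Step 7
Reactants: 17 1,3,5-tris(benzyloxy)-2,4-bis[(3-butanoyl-2,4-dihydroxy-6-methoxy-5-methylphenyl)methyl]benzene
Product: 18 2,4-bis[(3-butanoyl-2,4-dihydroxy-6-methoxy-5-methylphenyl)methyl]benzene-1,3,5-triol
Conditions: H2 (1 atm), Pd/C, EtOAc–MeOH, rt
Reagents that add atoms: none
Why: Catalytic hydrogenolysis should remove the three aryl benzyl ethers, while the hydrogen-bonded hindered aryl ketones, the methyl ethers and the diarylmethane C–C bonds are inert at 1 atm.

Step 8
Reactants: 18 2,4-bis[(3-butanoyl-2,4-dihydroxy-6-methoxy-5-methylphenyl)methyl]benzene-1,3,5-triol; 19 butanenitrile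
Product: 21 1-{3,5-bis[(3-butanoyl-2,4-dihydroxy-6-methoxy-5-methylphenyl)methyl]-2,4,6-trihydroxyphenyl}butan-1-one, via ketiminium chloride 20 (not isolated)
Conditions: 19, ZnCl2, HCl (g), Et2O–EtOAc, 0 °C; then H2O, 90 °C
Reagents that add atoms: water O
Why: Houben–Hoesch acylation, since carbon 1 of ring A is the only unsubstituted aromatic carbon of 18 and lies between two hydroxyls of a phloroglucinol ring, so the nitrilium species should attack there and hydrolysis of the ketiminium salt gives the aryl ketone without O-acylation.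

**Compound list**

1 | phloroglucinol (benzene-1,3,5-triol) | Oc1cc(O)cc(O)c1 | starting material
2 | bis(N,N-dimethyliminium) dichloride of 2,4,6-trihydroxybenzene-1,3-dicarbaldehyde | C[N+](C)=Cc1c(O)cc(O)c(C=[N+](C)C)c1O.[Cl-].[Cl-] | intermediate
3 | 2,4,6-trihydroxybenzene-1,3-dicarbaldehyde | O=Cc1c(O)cc(O)c(C=O)c1O | intermediate
4 | benzyl bromide | BrCc1ccccc1 | starting material
5 | 2,4,6-tris(benzyloxy)benzene-1,3-dicarbaldehyde | O=Cc1c(OCc2ccccc2)cc(OCc2ccccc2)c(C=O)c1OCc1ccccc1 | intermediate
6 | Meldrum's acid (2,2-dimethyl-1,3-dioxane-4,6-dione) | CC1(C)OC(=O)CC(=O)O1 | starting material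
7 | 5,5'-{[2,4,6-tris(benzyloxy)-1,3-phenylene]dimethanylylidene}bis(2,2-dimethyl-1,3-dioxane-4,6-dione) | CC1(C)OC(=O)C(=Cc2c(OCc3ccccc3)cc(OCc3ccccc3)c(C=C3C(=O)OC(C)(C)OC3=O)c2OCc2ccccc2)C(=O)O1 | intermediate
8 | 5,5'-{[2,4,6-tris(benzyloxy)-1,3-phenylene]bis(methylene)}bis(2,2-dimethyl-1,3-dioxane-4,6-dione) | CC1(C)OC(=O)C(Cc2c(OCc3ccccc3)cc(OCc3ccccc3)c(CC3C(=O)OC(C)(C)OC3=O)c2OCc2ccccc2)C(=O)O1 | intermediate
9 | 3,3'-[2,4,6-tris(benzyloxy)-1,3-phenylene]dipropanoic acid | OC(=O)CCc1c(OCc2ccccc2)cc(OCc2ccccc2)c(CCC(=O)O)c1OCc1ccccc1 | intermediate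
10 | methyl hydrogen methylmalonate (3-methoxy-2-methyl-3-oxopropanoic acid, racemic) | COC(=O)C(C)C(=O)O | starting material
11 | 3,3'-[2,4,6-tris(benzyloxy)-1,3-phenylene]bis[1-(1H-imidazol-1-yl)propan-1-one] | O=C(CCc1c(OCc2ccccc2)cc(OCc2ccccc2)c(CCC(=O)n2ccnc2)c1OCc1ccccc1)n1ccnc1 | intermediate
12 | dimethyl 5,5'-[2,4,6-tris(benzyloxy)-1,3-phenylene]bis(2-methyl-3-oxopentanoate) (stereoisomer mixture) | COC(=O)C(C)C(=O)CCc1c(OCc2ccccc2)cc(OCc2ccccc2)c(CCC(=O)C(C)C(=O)OC)c1OCc1ccccc1 | intermediate
13 | methyl 3-oxohexanoate | CCCC(=O)CC(=O)OC | starting material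
14 | tetralithium salt of the bis(alpha,gamma-dianion) of 12 | COC([O-])=C(C)C([O-])=CCc1c(OCc2ccccc2)cc(OCc2ccccc2)c(CC=C([O-])C(C)=C([O-])OC)c1OCc1ccccc1.[Li+].[Li+].[Li+].[Li+] | intermediate
15 | dimethyl 4,4'-{[2,4,6-tris(benzyloxy)-1,3-phenylene]bis(methylene)}bis(2-methyl-3,5,7-trioxodecanoate) (stereoisomer mixture, drawn in the neutral keto form) | CCCC(=O)CC(=O)C(Cc1c(OCc2ccccc2)cc(OCc2ccccc2)c(CC(C(=O)CC(=O)CCC)C(=O)C(C)C(=O)OC)c1OCc1ccccc1)C(=O)C(C)C(=O)OC | intermediate
16 | 1,3,5-tris(benzyloxy)-2,4-bis[(3-butanoyl-2,4,6-trihydroxy-5-methylphenyl)methyl]benzene | CCCC(=O)c1c(O)c(C)c(O)c(Cc2c(OCc3ccccc3)cc(OCc3ccccc3)c(Cc3c(O)c(C(=O)CCC)c(O)c(C)c3O)c2OCc2ccccc2)c1O | intermediate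
17 | 1,3,5-tris(benzyloxy)-2,4-bis[(3-butanoyl-2,4-dihydroxy-6-methoxy-5-methylphenyl)methyl]benzene | CCCC(=O)c1c(O)c(C)c(OC)c(Cc2c(OCc3ccccc3)cc(OCc3ccccc3)c(Cc3c(O)c(C(=O)CCC)c(O)c(C)c3OC)c2OCc2ccccc2)c1O | intermediate
18 | 2,4-bis[(3-butanoyl-2,4-dihydroxy-6-methoxy-5-methylphenyl)methyl]benzene-1,3,5-triol | CCCC(=O)c1c(O)c(C)c(OC)c(Cc2c(O)cc(O)c(Cc3c(O)c(C(=O)CCC)c(O)c(C)c3OC)c2O)c1O | intermediate
19 | butanenitrile | CCCC#N | starting material
20 | 1-{3,5-bis[(3-butanoyl-2,4-dihydroxy-6-methoxy-5-methylphenyl)methyl]-2,4,6-trihydroxyphenyl}butan-1-iminium chloride | CCCC(=[NH2+])c1c(O)c(Cc2c(O)c(C(=O)CCC)c(O)c(C)c2OC)c(O)c(Cc2c(O)c(C(=O)CCC)c(O)c(C)c2OC)c1O.[Cl-] | intermediate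
21 | 1-{3,5-bis[(3-butanoyl-2,4-dihydroxy-6-methoxy-5-methylphenyl)methyl]-2,4,6-trihydroxyphenyl}butan-1-one (CNP0264591.0, achiral) | CCCC(=O)c1c(O)c(Cc2c(O)c(C(=O)CCC)c(O)c(C)c2OC)c(O)c(Cc2c(O)c(C(=O)CCC)c(O)c(C)c2OC)c1O | target

**Step count**

Total steps: 8. Longest linear sequence: 8 steps (1 to 21).

**Steps most likely to fail**

Step 5 (key step, proposed new method). Attack of the branched carbanion B1 on an ester that is deactivated as an enolate may be slow, and proton transfer from an arm that has already been acylated could quench the other arm, so the reaction may stop after one arm or none. In the alkoxide phase, retro-Claisen cleavage at the branched 1,3-diketone or closure through oxygen to a pyranone could consume the chain before it aromatises.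
Fallback with known chemistry, setting out from 1 and coming back at 21: the rings B are made as arenes instead of being folded. Houben–Hoesch butanoylation of 1 with 19 (ZnCl2, HCl, Et2O; then hot water) gives 1-(2,4,6-trihydroxyphenyl)butan-1-one F1. A double Mannich reaction (aqueous CH2O, Me2NH, EtOH, rt) then gives 1-{3,5-bis[(dimethylamino)methyl]-2,4,6-trihydroxyphenyl}butan-1-one F2. In parallel, commercial 2-methylbenzene-1,3,5-triol is acylated with 19 in the same way to 1-(2,4,6-trihydroxy-3-methylphenyl)butan-1-one F3, whose para hydroxyl is methylated (Me2SO4, 1 equiv, K2CO3, acetone) to 1-(2,6-dihydroxy-4-methoxy-3-methylphenyl)butan-1-one F4 (aspidinol). Heating F2 with F4 (2.2 equiv, 1,4-dioxane, reflux) should expel the amine twice; each ortho-quinone methide of ring A is captured by the single free ring carbon of F4, which gives 21 directly. Ring A of F2 is fully substituted, so it cannot condense with itself.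

Step 8. Ipso-protonation of the electron-rich rings under HCl/ZnCl2, or during the hot aqueous hydrolysis, could cleave or migrate the methylene bridges, and the hindered ketiminium salt may hydrolyse slowly.
Fallback, setting out from 17 and coming back at 21: the acyl group is put on before deprotection. Friedel–Crafts acylation of the still benzylated ring A of 17 at its carbon 1 (the only free position of an activated ring) uses the mixed anhydride of butanoic acid and (CF3CO)2O (CH2Cl2, 0 °C to rt; NaHCO3/MeOH work-up to cleave any aryl ester formed on the ring B phenols). It should give 1-{2,4,6-tris(benzyloxy)-3,5-bis[(3-butanoyl-2,4-dihydroxy-6-methoxy-5-methylphenyl)methyl]phenyl}butan-1-one F5. Hydrogenolysis of F5 (H2, Pd/C, EtOAc–MeOH) then gives 21 as the last step, with no metal Lewis acid and no ketimine hydrolysis on the free polyphenol.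

Step 6. Methylation may run on to the chelated B2/B4 hydroxyls, or the fully substituted ring B phenoxide may be methylated on carbon with loss of aromaticity, so that the two B6 ethers are not obtained cleanly.
Fallback, setting out from 16 and coming back at 18: selectivity is moved from ether formation to ether cleavage. Exhaustive methylation of 16 (Me2SO4 in excess, K2CO3, acetone, reflux) gives 1,3,5-tris(benzyloxy)-2,4-bis[(3-butanoyl-2,4,6-trimethoxy-5-methylphenyl)methyl]benzene F6. BCl3 (excess, pentamethylbenzene as benzyl cation scavenger, CH2Cl2, −78 °C to rt) should then cleave, by chelation to each ketone, the B2 and B4 methyl ethers and also the three benzyl ethers. The B6 ether has no carbonyl neighbour and should remain, so 18 is reached directly and step 7 is not needed.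

**Further compounds**

F1 | step 5 | 1-(2,4,6-trihydroxyphenyl)butan-1-one | CCCC(=O)c1c(O)cc(O)cc1O
F2 | step 5 | 1-{3,5-bis[(dimethylamino)methyl]-2,4,6-trihydroxyphenyl}butan-1-one | CCCC(=O)c1c(O)c(CN(C)C)c(O)c(CN(C)C)c1O
F3 | step 5 | 1-(2,4,6-trihydroxy-3-methylphenyl)butan-1-one | CCCC(=O)c1c(O)cc(O)c(C)c1O
F4 | step 5 | 1-(2,6-dihydroxy-4-methoxy-3-methylphenyl)butan-1-one (aspidinol) | CCCC(=O)c1c(O)cc(OC)c(C)c1O
F5 | step 8 | 1-{2,4,6-tris(benzyloxy)-3,5-bis[(3-butanoyl-2,4-dihydroxy-6-methoxy-5-methylphenyl)methyl]phenyl}butan-1-one | CCCC(=O)c1c(OCc2ccccc2)c(Cc2c(O)c(C(=O)CCC)c(O)c(C)c2OC)c(OCc2ccccc2)c(Cc2c(O)c(C(=O)CCC)c(O)c(C)c2OC)c1OCc1ccccc1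
F6 | step 6 | 1,3,5-tris(benzyloxy)-2,4-bis[(3-butanoyl-2,4,6-trimethoxy-5-methylphenyl)methyl]benzene | CCCC(=O)c1c(OC)c(C)c(OC)c(Cc2c(OCc3ccccc3)cc(OCc3ccccc3)c(Cc3c(OC)c(C(=O)CCC)c(OC)c(C)c3OC)c2OCc2ccccc2)c1OC
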